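The route cuts the C9–C10 bond of ring B. The adjacent quaternary C10 and tertiary C9, followed by the C7=C8 alkene conjugated with the C17 carboxyl, are the signature of a radical addition–elimination. Hydrogen-atom transfer to C1 of a ring A cyclohexene generates the tertiary C10 radical. This radical attacks C9 of a 2-(1-acetoxyalkyl)enoate, and departure of the C7 acetate installs the C7=C8 enoate. One operation closes ring B, forges C9–C10, and sets C9 and C10 from the C5 stereocentre and the enoate geometry. The precursor is an (S)-α-cyclogeranyl ring linked through C6–C7(OAc) to a Z tert-butyl enoate whose chain ends in a ketal-masked methyl ketone.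

Key step: step 9

Remarks on the chemistry (labdane numbering: decalin C1–C10, C17 on C8, C20 on C10, side chain C11–C16)
- Assumption: C7 is carried as a mixture of epimers, because no reliable induction from C5 can be expected in step 7 and the centre is erased in step 9.
- In the chair-like closure only the 7R epimer holds its acetate axial (α), parallel to the enolate π system. The 7S epimer holds it equatorial and is poorly aligned, so step 9 ends with a DBU treatment that brings both epimers to one product.
- C17 is carried as a tert-butyl ester. One acid treatment after the key step frees the C17 acid and the C13 ketone together. No reduction–reoxidation at C17 is then needed, and two primary allylic alcohols never have to be told apart.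
- The target was checked as (5S,9R,10S,13E): trans-decalin, C20 β-axial, H-5 and H-9 α, and C11 β-equatorial.

Step 1
Reactants: 1 isobutyraldehyde; 2 ethyl vinyl ketone
Product: 4 2,4,4-trimethylcyclohex-2-en-1-one, via keto aldehyde 3 (not isolated)
Conditions: H2SO4 (cat.), toluene, 45 °C, then reflux (Dean–Stark)
Reagents that add atoms: none
Why: Acid-catalysed Robinson annulation, in which the enol of 1 adds in Michael fashion to 2 and, in 3, only the ethyl CH2 of the ketone can condense with the non-enolisable aldehyde to form a six-membered ring, so a single enone should result.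

Step 2
Reactants: 4 2,4,4-trimethylcyclohex-2-en-1-one
Product: 5 (R)-2,4,4-trimethylcyclohex-2-en-1-ol
Conditions: (S)-Me-CBS [(3aS)-1-methyl-3,3-diphenyltetrahydro-1H,3H-pyrrolo[1,2-c][1,3,2]oxazaborole] (10 mol %), BH3·SMe2 (0.6 equiv), THF, −20 °C; aqueous work-up
Reagents that add atoms: none
Why: Corey–Bakshi–Shibata 1,2-reduction, in which the methyl-bearing alkene arm behaves as the large substituent and the ring CH2 as the small one, so the (S)-catalyst should deliver hydride to the face that gives the R carbinol.

Step 3
Reactants: 5 (R)-2,4,4-trimethylcyclohex-2-en-1-ol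
Product: 7 ethyl 2-[(1S)-2,6,6-trimethylcyclohex-2-en-1-yl]acetate, via ketene acetal 6 (not isolated)
Conditions: MeC(OEt)3 (excess), EtCO2H (cat.), 140 °C, EtOH distilled off
Reagents that add atoms: triethyl orthoacetate, CC(OCC)(OCC)OCC
Why: Johnson–Claisen rearrangement, in which 6 undergoes a suprafacial [3,3] shift that forms C5–C6 on the ring face vacated by the C–O bond, so the R carbinol configuration is relayed to 5S while the alkene moves to C1=C10.

Step 4
Reactants: 7 ethyl 2-[(1S)-2,6,6-trimethylcyclohex-2-en-1-yl]acetate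
Product: 8 2-[(1S)-2,6,6-trimethylcyclohex-2-en-1-yl]acetaldehyde
Conditions: i-Bu2AlH (DIBAL-H, 1.05 equiv), CH2Cl2, −78 °C; aq. potassium sodium tartrate
Reagents that add atoms: none
Why: Partial ester reduction, in which the tetrahedral aluminium hemiacetal persists at −78 °C and collapses to the aldehyde only on work-up, while C5 is β to the carbonyl and cannot epimerise.

Step 5
Reactants: 9 hex-5-yn-2-one
Product: 10 2-(but-3-yn-1-yl)-2-methyl-1,3-dioxolane
Conditions: HOCH2CH2OH, p-TsOH·H2O (cat.), toluene, reflux (Dean–Stark)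
Reagents that add atoms: ethylene glycol, OCCO
Why: Acid-catalysed ketalisation driven by azeotropic removal of water, to which the terminal alkyne is inert.

Step 6
Reactants: 10 2-(but-3-yn-1-yl)-2-methyl-1,3-dioxolane
Product: 12 tert-butyl 5-(2-methyl-1,3-dioxolan-2-yl)pent-2-ynoate, via lithium acetylide 11 (not isolated)
Conditions: n-BuLi, THF, −78 °C; Boc2O, −78 → 0 °C
Reagents that add atoms: di-tert-butyl dicarbonate, CC(C)(C)OC(=O)OC(=O)OC(C)(C)C
Why: Alkoxycarbonylation of a lithium acetylide, in which C-acylation by Boc2O gives the ynoate and the bulky ester resists a second addition.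

Step 7
Reactants: 12 tert-butyl 5-(2-methyl-1,3-dioxolan-2-yl)pent-2-ynoate; 8 2-[(1S)-2,6,6-trimethylcyclohex-2-en-1-yl]acetaldehyde
Product: 14 tert-butyl (Z)-2-{(1RS)-1-hydroxy-2-[(1S)-2,6,6-trimethylcyclohex-2-en-1-yl]ethyl}-5-(2-methyl-1,3-dioxolan-2-yl)pent-2-enoate, via vinylalane 13 (not isolated)
Conditions: 12 (1.4 equiv), i-Bu2AlH (1.3 equiv), HMPA, THF, 0 °C; then 8, 0 °C → rt; aq. potassium sodium tartrate
Reagents that add atoms: none
Why: Vinylalumination, in which HMPA-modified i-Bu2AlH adds H (to C9) and Al (to C8) syn across the ynoate and 13 attacks the aldehyde with retention, so C7 ends up cis to H-9 and trans to C11 (Z), while C7 itself forms as both epimers, which is harmless because step 9 erases it.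

Step 8
Reactants: 14 the Z hydroxy enoate
Product: 15 tert-butyl (Z)-2-{(1RS)-1-acetoxy-2-[(1S)-2,6,6-trimethylcyclohex-2-en-1-yl]ethyl}-5-(2-methyl-1,3-dioxolan-2-yl)pent-2-enoate
Conditions: Ac2O, pyridine, DMAP (cat.), CH2Cl2, 0 °C → rt
Reagents that add atoms: acetic anhydride, CC(=O)OC(C)=O
Why: DMAP-catalysed acetylation of the secondary allylic alcohol, which touches neither the enoate geometry, the ketal nor C5.

Step 9
Reactants: 15 the acetoxy Z-enoate
Product: 17 tert-butyl (5S,9R,10S)-13,13-ethylenedioxy-14,15-dinorlabd-7-en-17-oate, via ester enolate 16 (not isolated)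
Conditions: Fe(acac)3 (30 mol %), PhSiH3 (3 equiv), degassed EtOH (0.02 M), 60 °C; then solvent switch to toluene, DBU (3 equiv), 60 °C
Reagents that add atoms: none
Why: Proposed new method: the iron hydride formed from Fe(acac)3 and PhSiH3 passes a hydrogen atom to C1 of the only electron-rich alkene, the tertiary C10 radical adds to the β-carbon C9 of the enoate, divalent iron reduces the resulting C8 radical to enolate 16, and 16 ejects the C7 acetate (E1cB), which places the alkene at C7–C8 while the silane turns over the trivalent iron acetate. The closest known reaction types are the intramolecular MHAT reductive olefin coupling (Giese type) onto acrylates and the intermolecular iron-hydride hydroallylation of alkenes with Morita–Baylis–Hillman acetates; what is new is their merger in a ring closure on a β-alkylated acceptor. Ring B closes 6-endo-trig, because C9 is the polarity-matched β-carbon whereas the 5-exo site C8 is the fully substituted α-carbon. C10 is controlled by C5: with the C5–C6 tether equatorial on ring A, the chair-like transition state that also operates in stepwise radical polyene cyclisations bonds C9 equatorially and leaves C20 axial (β), which gives the trans-decalin. C9 is controlled by the alkene geometry, since C11 stands trans to C7 in the Z-enoate and therefore becomes equatorial (β, H-9 α). The step needs chemoselective hydrogen-atom transfer, which is secured by keeping the side-chain unsaturation masked as the C13 ketal and by the steric shielding of the trisubstituted tert-butyl enoate, and it needs convergence of both C7 epimers, which is secured by the DBU finish that completes acetate loss for the epimer whose leaving group lies equatorial.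

Step 10
Reactants: 17 tert-butyl (5S,9R,10S)-13,13-ethylenedioxy-14,15-dinorlabd-7-en-17-oate
Product: 18 (5S,9R,10S)-13-oxo-14,15-dinorlabd-7-en-17-oic acid
Conditions: TFA–CH2Cl2–H2O, 0 °C → rt
Reagents that add atoms: water, O
Why: Acidolysis, in which the tert-butyl ester cleaves by alkyl–oxygen ionisation (AAL1) regardless of the hindrance at C17 and the dioxolane hydrolyses through its oxocarbenium ion, while the electron-poor C7=C8 alkene and the three stereocentres are inert to acid.

Step 11
Reactants: 18 (5S,9R,10S)-13-oxo-14,15-dinorlabd-7-en-17-oic acid; 19 triethyl phosphonoacetate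
Product: 21 (5S,9R,10S,13E)-15-ethoxy-15-oxolabda-7,13-dien-17-oic acid, via phosphonate carbanion 20 (not isolated)
Conditions: 19 (3 equiv), NaH (4 equiv), THF, 0 → 50 °C; then 1 M HCl
Reagents that add atoms: none
Why: Horner–Wadsworth–Emmons olefination of the methyl ketone, whose reversible addition should favour the ester trans to the larger C12 chain (13E, the minor 13Z isomer being removed by chromatography), while the C17 carboxylate formed in situ is inert to the carbanion and protects C9 from γ-deprotonation.

Step 12
Reactants: 21 (5S,9R,10S,13E)-15-ethoxy-15-oxolabda-7,13-dien-17-oic acid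
Product: 23 (5S,9R,10S,13E)-15-hydroxylabda-7,13-dien-17-oic acid, via aluminium carboxylate 22 (not isolated)
Conditions: i-Bu2AlH (4 equiv), CH2Cl2, −78 °C; aq. potassium sodium tartrate, then citric acid to pH 4
Reagents that add atoms: none
Why: Chemoselective 1,2-reduction, in which the first equivalent of i-Bu2AlH turns the acid into carboxylate 22, whose conjugated, electron-rich and C9-flanked carbonyl should be far less electrophilic at −78 °C than the unhindered C15 ethyl ester, which is reduced to the allylic alcohol with the 13E geometry retained.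

Step 13
Reactants: 23 (5S,9R,10S,13E)-15-hydroxylabda-7,13-dien-17-oic acid
Product: 24 (5S,9R,10S,13E)-15-(isobutyryloxy)labda-7,13-dien-17-oic acid (CNP0191003.1)
Conditions: (i-PrCO)2O (1.5 equiv), Et3N, DMAP (cat.), CH2Cl2, 0 °C → rt; aq. NaHCO3 stir, then citric acid to pH 4
Reagents that add atoms: isobutyric anhydride, CC(C)C(=O)OC(=O)C(C)C
Why: DMAP-catalysed esterification of the only hydroxyl group, in which the primary allylic alcohol is acylated without affecting the 13E alkene and any acyl transfer to the C17 carboxyl group is reversed by the aqueous NaHCO3 stir.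

Compound list
1 | isobutyraldehyde | CC(C)C=O | starting material
2 | ethyl vinyl ketone | C=CC(=O)CC | starting material
3 | 2,2-dimethyl-5-oxoheptanal | CCC(=O)CCC(C)(C)C=O | intermediate
4 | 2,4,4-trimethylcyclohex-2-en-1-one | CC1=CC(C)(C)CCC1=O | intermediate
5 | (R)-2,4,4-trimethylcyclohex-2-en-1-ol | O[C@@H]1CCC(C)(C)C=C1C | intermediate
6 | (R)-6-(1-ethoxyvinyloxy)-1,3,3-trimethylcyclohex-1-ene | C=C(OCC)O[C@@H]1CCC(C)(C)C=C1C | intermediate
7 | ethyl 2-[(1S)-2,6,6-trimethylcyclohex-2-en-1-yl]acetate | CC1=CCCC(C)(C)[C@@H]1CC(=O)OCC | intermediate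
8 | 2-[(1S)-2,6,6-trimethylcyclohex-2-en-1-yl]acetaldehyde | CC1=CCCC(C)(C)[C@@H]1CC=O | intermediate
9 | hex-5-yn-2-one | CC(=O)CCC#C | starting material
10 | 2-(but-3-yn-1-yl)-2-methyl-1,3-dioxolane | C#CCCC1(C)OCCO1 | intermediate
11 | lithium acetylide of 10 | [Li]C#CCCC1(C)OCCO1 | intermediate
12 | tert-butyl 5-(2-methyl-1,3-dioxolan-2-yl)pent-2-ynoate | CC(C)(C)OC(=O)C#CCCC1(C)OCCO1 | intermediate
13 | tert-butyl (E)-2-(diisobutylalumanyl)-5-(2-methyl-1,3-dioxolan-2-yl)pent-2-enoate (Al cis to H-9) | CC(C)C[Al](CC(C)C)/C(C(=O)OC(C)(C)C)=C/CCC1(C)OCCO1 | intermediate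
14 | tert-butyl (Z)-2-{(1RS)-1-hydroxy-2-[(1S)-2,6,6-trimethylcyclohex-2-en-1-yl]ethyl}-5-(2-methyl-1,3-dioxolan-2-yl)pent-2-enoate (C7 epimers) | CC1=CCCC(C)(C)[C@@H]1CC(O)/C(C(=O)OC(C)(C)C)=C/CCC2(C)OCCO2 | intermediate
15 | tert-butyl (Z)-2-{(1RS)-1-acetoxy-2-[(1S)-2,6,6-trimethylcyclohex-2-en-1-yl]ethyl}-5-(2-methyl-1,3-dioxolan-2-yl)pent-2-enoate (C7 epimers; key-step precursor) | CC1=CCCC(C)(C)[C@@H]1CC(OC(C)=O)/C(C(=O)OC(C)(C)C)=C/CCC2(C)OCCO2 | intermediate
16 | C8 ester enolate of tert-butyl 7-acetoxy-13,13-ethylenedioxy-14,15-dinorlabdan-17-oate (iron-bound, drawn as the anion) | CC3(CC[C@H]1C(=C([O-])OC(C)(C)C)C(OC(C)=O)C[C@H]2C(C)(C)CCC[C@]12C)OCCO3 | intermediate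
17 | tert-butyl (5S,9R,10S)-13,13-ethylenedioxy-14,15-dinorlabd-7-en-17-oate (key-step product) | CC3(CC[C@H]1C(C(=O)OC(C)(C)C)=CC[C@H]2C(C)(C)CCC[C@]12C)OCCO3 | intermediate
18 | (5S,9R,10S)-13-oxo-14,15-dinorlabd-7-en-17-oic acid | CC(=O)CC[C@H]1C(C(=O)O)=CC[C@H]2C(C)(C)CCC[C@]12C | intermediate
19 | triethyl phosphonoacetate | CCOC(=O)CP(=O)(OCC)OCC | starting material
20 | sodium salt of the triethyl phosphonoacetate carbanion | CCOC(=O)[CH-]P(=O)(OCC)OCC.[Na+] | intermediate
21 | (5S,9R,10S,13E)-15-ethoxy-15-oxolabda-7,13-dien-17-oic acid | C/C(=C\C(=O)OCC)CC[C@H]1C(C(=O)O)=CC[C@H]2C(C)(C)CCC[C@]12C | intermediate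
22 | diisobutylaluminium carboxylate of 21 | C/C(=C\C(=O)OCC)CC[C@H]1C(C(=O)O[Al](CC(C)C)CC(C)C)=CC[C@H]2C(C)(C)CCC[C@]12C | intermediate
23 | (5S,9R,10S,13E)-15-hydroxylabda-7,13-dien-17-oic acid | C/C(=C\CO)CC[C@H]1C(C(=O)O)=CC[C@H]2C(C)(C)CCC[C@]12C | intermediate
24 | (5S,9R,10S,13E)-15-(isobutyryloxy)labda-7,13-dien-17-oic acid | C/C(=C\COC(=O)C(C)C)CC[C@H]1C(C(=O)O)=CC[C@H]2C(C)(C)CCC[C@]12C | target

Total step count: 13. Longest linear sequence: 11 steps (steps 1–4 and 7–13, from 1 and 2). Steps 5 and 6 form the short branch.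

Steps most likely to fail

1. Step 9.
   - What may go wrong: hydrogen-atom transfer to the enoate instead of the ring A alkene, with reductive loss of the acetate before any C–C bond forms; enolate protonation outrunning acetate expulsion; erosion of the chair preference, and with it of the facial selectivity at C10 and C9.
   - Fallback: known chemistry that separates C–C bond formation from alkene installation. It sets out from 14 and comes back at 17. Alcohol 14 carries no leaving group and is submitted to an ordinary intramolecular MHAT reductive olefin coupling (Fe(acac)3, PhSiH3, EtOH, 60 °C). The enolate can then only be protonated, which should give tert-butyl 7-hydroxy-13,13-ethylenedioxy-14,15-dinorlabdan-17-oate F1. Mesylation (MsCl, Et3N, CH2Cl2, 0 °C) gives tert-butyl 7-(methanesulfonyloxy)-13,13-ethylenedioxy-14,15-dinorlabdan-17-oate F2. DBU in warm toluene then removes the sulfonate by E1cB elimination through the C8 ester enolate, which can place the alkene only at C7–C8, and this gives 17.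

2. Step 7.
   - What may go wrong: leakage of the vinylalane geometry through its allenolate form, which would later invert C9; competing reduction or enolisation of the aldehyde.
   - Fallback: the geometry is fixed by a halo-aldol reaction and a stereoretentive cross-coupling. It sets out from 8 and comes back at 14. Aldehyde 8, tert-butyl propiolate and MgI2 (CH2Cl2, 0 °C) undergo the iodide-triggered β-iodo Morita–Baylis–Hillman reaction to give tert-butyl (Z)-2-{1-hydroxy-2-[(1S)-2,6,6-trimethylcyclohex-2-en-1-yl]ethyl}-3-iodoacrylate F3, in which iodine stands trans to C7. Separately, hydroboration of commercial 2-methyl-2-vinyl-1,3-dioxolane with 9-BBN-H gives 9-[2-(2-methyl-1,3-dioxolan-2-yl)ethyl]-9-borabicyclo[3.3.1]nonane F4. A B-alkyl Suzuki–Miyaura coupling of the two (Pd(dppf)Cl2, AsPh3, Cs2CO3, DMF–THF–H2O, rt) replaces iodine by C11 with retention and gives 14.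

3. Step 12.
   - What may go wrong: loss of chemoselectivity through hydride attack on the aluminium carboxylate at C17, or reduction at C15 that stops halfway.
   - Fallback: selectivity in the reduction is given up on purpose. It sets out from 21 and comes back at 24. LiAlH4 (Et2O, 0 °C → rt) reduces both carboxyl groups to (5S,9R,10S,13E)-labda-7,13-diene-15,17-diol F5. The unhindered C15 alcohol is acylated in preference to the C17 alcohol, which is flanked by C9 and its side chain (isobutyryl chloride 1.0 equiv, 2,4,6-collidine, CH2Cl2, −78 °C), to give (13E)-17-hydroxylabda-7,13-dien-15-yl isobutyrate F6. MnO2 (CH2Cl2, rt) gives (13E)-17-oxolabda-7,13-dien-15-yl isobutyrate F7. Pinnick oxidation (NaClO2, NaH2PO4, 2-methylbut-2-ene, t-BuOH–H2O) then gives 24.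

Further compounds
F1 | step 9 | tert-butyl 7-hydroxy-13,13-ethylenedioxy-14,15-dinorlabdan-17-oate (5α-H, 9α-H, 10β-CH3; C7 and C8 epimers) | CC3(CC[C@H]1C(C(=O)OC(C)(C)C)C(O)C[C@H]2C(C)(C)CCC[C@]12C)OCCO3
F2 | step 9 | tert-butyl 7-(methanesulfonyloxy)-13,13-ethylenedioxy-14,15-dinorlabdan-17-oate | CC3(CC[C@H]1C(C(=O)OC(C)(C)C)C(OS(C)(=O)=O)C[C@H]2C(C)(C)CCC[C@]12C)OCCO3
F3 | step 7 | tert-butyl (Z)-2-{1-hydroxy-2-[(1S)-2,6,6-trimethylcyclohex-2-en-1-yl]ethyl}-3-iodoacrylate | CC1=CCCC(C)(C)[C@@H]1CC(O)/C(C(=O)OC(C)(C)C)=C/I
F4 | step 7 | 9-[2-(2-methyl-1,3-dioxolan-2-yl)ethyl]-9-borabicyclo[3.3.1]nonane | CC1(CCB2C3CCCC2CCC3)OCCO1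
F5 | step 12 | (5S,9R,10S,13E)-labda-7,13-diene-15,17-diol | C/C(=C\CO)CC[C@H]1C(CO)=CC[C@H]2C(C)(C)CCC[C@]12C
F6 | step 12 | (13E)-17-hydroxylabda-7,13-dien-15-yl isobutyrate | C/C(=C\COC(=O)C(C)C)CC[C@H]1C(CO)=CC[C@H]2C(C)(C)CCC[C@]12C
F7 | step 12 | (13E)-17-oxolabda-7,13-dien-15-yl isobutyrate | C/C(=C\COC(=O)C(C)C)CC[C@H]1C(C=O)=CC[C@H]2C(C)(C)CCC[C@]12C
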